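Late in the earlier runs left-handed product sinks from 64 % and 63 % at 20.0 h to 51 % at 50.0 h, towards half of the charge, since the products of the two hands are mirror images.

| flask | left-handed substrate | right-handed substrate | partner | remark | time |
|---|---|---|---|---|---|
| north-west | 0.25 M | 0.25 M | 2 M | run made earlier |  |
| north-east | 0.38 M | 0.38 M | 2 M | run made earlier |  |
| flask | 0.50 M | 0.50 M | 2.00 M |  | 2.0 d |

| run | time / h | left-handed product / % | left-handed substrate / % |
|---|---|---|---|
| north-west | 2.50 | 47 | 15 |
| north-west | 8.00 | 72 | 7 |
| north-west | 20.0 | 64 | 1 |
| north-west | 50.0 | 51 | 1 |
| north-east | 2.50 | 44 | 21 |
| north-east | 8.00 | 69 | 7 |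
| north-east | 20.0 | 63 | 4 |
| north-east | 50.0 | 51 | 0 |

(each reading ± 1.5 percentage points)

1. time, not beyond 2.0 d, at which the flask holds most left-handed product
2. the amount of left-handed product, in percent of the left-handed substrate and right-handed substrate together charged, at that time

Read as a decay of the excess over that half, the two runs together give a relaxation rate of 0.0868 h⁻¹. This is a rough reading, with a last excess of 1 percentage point against a scatter of 1.5 points. Earlier, between 2.50 h and 8.00 h, left-handed substrate in the two runs together drains at 0.172 h⁻¹, with a mean of 1.37 M of partner left over.

Two chemists differ on the flask. The first takes partner as constant (pseudo-first-order) and expects the highest reading of the runs again, 72 % at 8.00 h. The second counts partner: the flask's substrates together use 1.00 M and leave 1.00 M, half of the charge.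

My own reckoning scales the drain to that leftover partner and divides it by the relaxation rate, which gives 1.44 for the flask. This is the feed ratio, the drain of substrate at leftover partner over the relaxation of the product excess, and I read 1 as the crossing where control passes from feed to inversion. The north-west run has 2.17, so the flask stands nearer the crossing, and I expect a lower peak, without a number.

The forecast sides with the second chemist at 68 % and 0.45 d: “In the flask, 1 M substrate depletes half the partner, so the late feed is slower.”

The flask gives 67.4 % at 0.454 d, lower than the north-west run's 70.0 % without the scatter.

    partner + right-handed substrate → right-handed product (k = 0.00290 M⁻¹ h⁻¹)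
    left-handed product ⇌ right-handed product (k = 0.0410 h⁻¹)
    partner + left-handed substrate → left-handed product (k = 0.350 M⁻¹ h⁻¹)
    left-handed substrate ⇌ right-handed substrate (k = 0.530 h⁻¹)

The first chemist's 72 % lies nearer the north-west run's highest value without the scatter, 70.0 %, than the flask's, and the substrates of that run together use 0.500 M of 2 M of partner, a quarter. The reaction of partner with right-handed substrate, 120 times slower at the start, makes no difference. In the flask, making of left-handed product falls from 5.75 times its using up at 0.117 d to 0.0473 at 2.00 d. A neighbour flask with 1.2 M of partner has a feed ratio of 0.289, past the crossing, and its best is 56.5 %. At 2.00 d that neighbour still holds 1.98 % of left-handed substrate and 20 % of its partner.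

The runs are calculated with constants of no real substance, noise included.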